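**Retrosynthetic overview**

1. Numbering used: ring A = C1–C5 and C10 (C4 bears CO2Me and CH3, C1=C10); ring B = C5–C10 (C8 bears C17; C9 bears C20 and the chain C11–C15 with C13).
2. Endgame: target ⇐ desilylation and acetylation at C15 ⇐ hydrogenation of an exocyclic C8=C17 alkene (sets C8) ⇐ Wittig reaction on a C8 ketone ⇐ deconjugative C9-methylation of a Δ9(10)-8-ketone (adds C20, sets C9, creates C1=C10).
3. Key disconnection: ring B by a Robinson-type [3+3] annulation. Michael addition forms C6–C7 and aldol condensation forms C9–C10, between a ring A α-methylene ketone (C6=C5–C10=O) and a chain-bearing β-keto ester (C7–C8(=O)–C9).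
4. Fragments and ring order: the ring A piece comes from a copper-catalysed enantioselective conjugate methylation (sets C4) and a Mannich reaction; the chain C11–C15 with C13 comes from (S)-citronellol. Ring A is carried from the start; ring B is closed in the key step.
5. Enabling feature: C8 lies between C7 and C9, the inner atoms of the two new ring B bonds, and the C1=C10 alkene of ring A is β,γ to C8. A temporary C8 carbonyl therefore makes C7 and C9 nucleophilic toward C6 and C10, places the alkene by deconjugative alkylation, and is finally converted into the C17 methyl.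

Key step: step 8

**Route**

Step 1
Reactants: 1 (S)-citronellol
Product: 2 (S)-[(3,7-dimethyloct-6-en-1-yl)oxy]triisopropylsilane
Conditions: TIPSCl, imidazole, DMF, rt
Reagents that add atoms: chlorotriisopropylsilane, CC(C)[Si](Cl)(C(C)C)C(C)C
Why: Silylation of the primary alcohol gives an ether that should survive the oxidative, strongly basic and organometallic steps that follow, and C13 (bought) is not touched.

Step 2
Reactants: 2
Product: 3 (S)-4-methyl-6-[(triisopropylsilyl)oxy]hexanoic acid
Conditions: RuCl3 (cat.), NaIO4, CCl4/MeCN/H2O, rt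
Reagents that add atoms: sodium periodate, [Na+].[O-][I](=O)(=O)=O; water, O
Why: RuO4-mediated oxidative cleavage of the trisubstituted alkene should give the carboxylic acid directly, so that the carbon to be excised sits in a carboxyl group.

Step 3
Reactants: 3
Product: 4 (R)-[(5-iodo-3-methylpentyl)oxy]triisopropylsilane
Conditions: PhI(OAc)2, I2, CCl4, hν, reflux
Reagents that add atoms: iodine, II
Why: Radical decarboxylative iodination (Hunsdiecker-type, through the acyl hypoiodite) should turn the primary acid into the primary iodide at C11 without affecting the remote stereocentre, whose descriptor changes only because iodine outranks oxygen.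

Step 4
Reactants: 5 allyl acetoacetate; 4
Product: 7 prop-2-en-1-yl (7S)-7-methyl-3-oxo-9-[(triisopropylsilyl)oxy]nonanoate, via acetoacetate dianion 6 (not isolated)
Conditions: NaH, THF, 0 °C; n-BuLi, 0 °C; then 4, 0 °C → rt; aq. NH4Cl
Reagents that add atoms: none
Why: γ-Alkylation of a β-keto ester dianion by a primary iodide is a dependable C–C bond formation and puts the chain on the future C9 while leaving the ester-activated future C7 free.

Step 5
Reactants: 8 methyl 3-oxocyclohex-1-ene-1-carboxylate
Product: 10 methyl (S)-1-methyl-3-[(trimethylsilyl)oxy]cyclohex-2-ene-1-carboxylate, via methylzinc enolate 9 (not isolated)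
Conditions: Me2Zn, Cu(OTf)2 (cat.), chiral sulfonate-bearing imidazolinium salt (NHC ligand precursor, cat.), t-BuOMe, −30 °C; then TMSOTf, −30 → 0 °C
Reagents that add atoms: dimethylzinc, C[Zn]C; trimethylsilyl triflate, C[Si](C)(C)OS(=O)(=O)C(F)(F)F
Why: Copper-catalysed enantioselective conjugate addition of a dialkylzinc to a β-ester-substituted cyclohexenone should create the C4 quaternary stereocentre under ligand control (ligand enantiomer chosen for S), and silylation of the zinc enolate fixes the enol ether regiospecifically toward C5.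

Step 6
Reactants: 10
Product: 11 methyl (1S)-2-[(dimethylamino)methyl]-1-methyl-3-oxocyclohexane-1-carboxylate (epimers at C2 of the ring)
Conditions: CH2=NMe2+ I−, CH2Cl2, 0 °C → rt; aq. NaHCO3
Reagents that add atoms: N,N-dimethylmethyleneiminium iodide, C=[N+](C)C.[I-]
Why: The Mannich reaction of the regiodefined silyl enol ether with a preformed iminium salt places C6 on C5 only, and the C5 configuration does not matter because C5 becomes trigonal in step 8.

Step 7
Reactants: 11
Product: 12 {[(2S)-2-(methoxycarbonyl)-2-methyl-6-oxocyclohexyl]methyl}trimethylammonium iodide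
Conditions: MeI, Et2O, rt
Reagents that add atoms: iodomethane, CI
Why: N-Quaternisation (Menshutkin reaction) turns the amine into a leaving group and gives a storable precursor of the sensitive α-methylene ketone.

Step 8
Reactants: 12; 7
Product: 15 7-allyl 1-methyl (1S,8aR)-1-methyl-5-{(3S)-3-methyl-5-[(triisopropylsilyl)oxy]pentyl}-6-oxo-1,2,3,4,6,7,8,8a-octahydronaphthalene-1,7-dicarboxylate (C7 epimers/enol), via α-methylene ketone 13 (not isolated), via Michael adduct 14 (not isolated)
Conditions: t-BuOK (2.2 equiv), t-BuOH/THF, 0 → 50 °C; aq. NH4Cl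
Reagents that add atoms: none
Why: Base-induced E1cB loss of NMe3 from 12 unmasks the α-methylene ketone 13 (C6=C5–C10=O), the ester-stabilised enolate of 7 adds through C7 to C6 (Michael addition, bond C6–C7), and the 1,5-diketone 14 closes by attack of the C9 enolate on the C10 carbonyl followed by E1cB dehydration to the C9=C10 enone (bond C9–C10). The closest known reaction type is the Robinson annulation in its Mannich-base/β-keto ester form, here run as a [3+3] union in which the donor ketone uses both of its α-carbons. Ring B closes in the aldol step, a 6-(enolendo)-exo-trig closure. The one new stereocentre, C5, is formed by protonation α to the C10 ketone and stays epimerisable in 14, so the slower ring closure selects between the two C5 epimers: with C6 equatorial on ring A, the epimer that puts CO2Me rather than CH3 into the axial site syn to the developing C10–O bond has the smaller 1,3-diaxial contact, which gives H-5 cis to the C4 methyl and C6 cis to CO2Me as in the target. The step needs C7 and not C9 as the Michael donor, which the allyl ester secures, and it needs C9→C10 and not C1→C8 as the productive aldol, which holds because only the first ketol can dehydrate to a conjugated enone while the bridged alternative reverts. The quaternary C4 cannot epimerise and the remote C13 is not involved.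

Step 9
Reactants: 15
Product: 17 methyl (1S,8aR)-1-methyl-5-{(3S)-3-methyl-5-[(triisopropylsilyl)oxy]pentyl}-6-oxo-1,2,3,4,6,7,8,8a-octahydronaphthalene-1-carboxylate, via β-keto acid 16 (not isolated)
Conditions: Pd(OAc)2 (cat.), PPh3, HCO2H, Et3N, THF, 40 °C
Reagents that add atoms: none
Why: Palladium-catalysed deallylation by formate (zerovalent palladium formed in situ) and spontaneous decarboxylation of the β-keto acid should remove the C7 activating group under near-neutral conditions that spare the methyl ester, the enone and the silyl ether; any minor C5 epimer is removed at this stage.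

Step 10
Reactants: 17
Product: 19 methyl (1S,5R,8aR)-1,5-dimethyl-5-{(3S)-3-methyl-5-[(triisopropylsilyl)oxy]pentyl}-6-oxo-1,2,3,5,6,7,8,8a-octahydronaphthalene-1-carboxylate, via potassium dienolate 18 (not isolated)
Conditions: t-BuOK, t-BuOH/THF, 0 °C → rt; then MeI, 0 °C → rt
Reagents that add atoms: iodomethane, CI
Why: Deconjugative α-alkylation of the extended dienolate (γ-deprotonation at the C1 methylene rather than at the hindered C5–H) should put C20 on C9 and move the alkene to C1=C10, and methyl iodide should attack axially through a chair-like transition state on the face of the axial H-5, so the chain stays equatorial and C9 has the target configuration.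

Step 11
Reactants: 19
Product: 20 methyl (1S,5S,8aR)-1,5-dimethyl-5-{(3S)-3-methyl-5-[(triisopropylsilyl)oxy]pentyl}-6-methylidene-1,2,3,5,6,7,8,8a-octahydronaphthalene-1-carboxylate
Conditions: Ph3PCH3Br, t-BuOK, toluene, 90 °C
Reagents that add atoms: methyltriphenylphosphonium bromide, C[P+](c1ccccc1)(c1ccccc1)c1ccccc1.[Br-]
Why: Wittig methylenation at elevated temperature should convert the hindered C8 ketone, whose activating role is over, into the carbon that becomes C17; C9 is quaternary, so no stereocentre is at risk.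

Step 12
Reactants: 20
Product: 21 methyl (1S,5S,6R,8aR)-1,5,6-trimethyl-5-{(3S)-3-methyl-5-[(triisopropylsilyl)oxy]pentyl}-1,2,3,5,6,7,8,8a-octahydronaphthalene-1-carboxylate
Conditions: H2 (3 atm), RhCl(PPh3)3 (cat.), benzene, rt
Reagents that add atoms: none
Why: Homogeneous hydrogenation should reduce only the 1,1-disubstituted exocyclic alkene, since the trisubstituted C1=C10 bond next to quaternary C9 is too hindered, and hydrogen should arrive on the face opposite the axial C9 methyl, making C17 equatorial and cis to C20.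

Step 13
Reactants: 21
Product: 22 methyl (1S,5S,6R,8aR)-5-[(3S)-5-hydroxy-3-methylpentyl]-1,5,6-trimethyl-1,2,3,5,6,7,8,8a-octahydronaphthalene-1-carboxylate
Conditions: TBAF, THF, rt
Reagents that add atoms: none
Why: Fluoride-induced desilylation frees the primary C15 alcohol and should leave the hindered tertiary methyl ester and the alkene untouched.

Step 14
Reactants: 22
Product: 23 methyl (1S,5S,6R,8aR)-5-[(3S)-5-acetoxy-3-methylpentyl]-1,5,6-trimethyl-1,2,3,5,6,7,8,8a-octahydronaphthalene-1-carboxylate (target)
Conditions: Ac2O, pyridine, DMAP (cat.), CH2Cl2, rt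
Reagents that add atoms: acetic anhydride, CC(=O)OC(C)=O
Why: Acylation of the primary alcohol under nucleophilic catalysis gives the acetate without touching any stereocentre.

**Compound list**

1 | (S)-citronellol | CC(C)=CCC[C@H](C)CCO | starting material
2 | (S)-[(3,7-dimethyloct-6-en-1-yl)oxy]triisopropylsilane | CC(C)=CCC[C@H](C)CCO[Si](C(C)C)(C(C)C)C(C)C | intermediate
3 | (S)-4-methyl-6-[(triisopropylsilyl)oxy]hexanoic acid | OC(=O)CC[C@H](C)CCO[Si](C(C)C)(C(C)C)C(C)C | intermediate
4 | (R)-[(5-iodo-3-methylpentyl)oxy]triisopropylsilane | ICC[C@H](C)CCO[Si](C(C)C)(C(C)C)C(C)C | intermediate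
5 | allyl acetoacetate (prop-2-en-1-yl 3-oxobutanoate) | CC(=O)CC(=O)OCC=C | starting material
6 | sodium lithium dianion of allyl acetoacetate | C=CCOC(=O)[CH-]C(=O)[CH2-].[Na+].[Li+] | intermediate (not isolated)
7 | prop-2-en-1-yl (7S)-7-methyl-3-oxo-9-[(triisopropylsilyl)oxy]nonanoate | C=CCOC(=O)CC(=O)CCC[C@H](C)CCO[Si](C(C)C)(C(C)C)C(C)C | intermediate
8 | methyl 3-oxocyclohex-1-ene-1-carboxylate | COC(=O)C1=CC(=O)CCC1 | starting material
9 | methylzinc enolate of methyl (S)-1-methyl-3-oxocyclohexane-1-carboxylate (enolate toward C2 of the ring) | COC(=O)[C@@]1(C)CCCC(O[Zn]C)=C1 | intermediate (not isolated)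
10 | methyl (S)-1-methyl-3-[(trimethylsilyl)oxy]cyclohex-2-ene-1-carboxylate | COC(=O)[C@@]1(C)CCCC(O[Si](C)(C)C)=C1 | intermediate
11 | methyl (1S)-2-[(dimethylamino)methyl]-1-methyl-3-oxocyclohexane-1-carboxylate (C2 epimers) | COC(=O)[C@@]1(C)CCCC(=O)C1CN(C)C | intermediate
12 | {[(2S)-2-(methoxycarbonyl)-2-methyl-6-oxocyclohexyl]methyl}trimethylammonium iodide | COC(=O)[C@@]1(C)CCCC(=O)C1C[N+](C)(C)C.[I-] | intermediate
13 | methyl (S)-1-methyl-2-methylidene-3-oxocyclohexane-1-carboxylate | COC(=O)[C@@]1(C)CCCC(=O)C1=C | intermediate (not isolated)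
14 | prop-2-en-1-yl (7S)-2-{[(2S)-2-(methoxycarbonyl)-2-methyl-6-oxocyclohexyl]methyl}-7-methyl-3-oxo-9-[(triisopropylsilyl)oxy]nonanoate (epimers at the two enolisable centres) | COC(=O)[C@@]1(C)CCCC(=O)C1CC(C(=O)OCC=C)C(=O)CCC[C@H](C)CCO[Si](C(C)C)(C(C)C)C(C)C | intermediate (not isolated)
15 | 7-allyl 1-methyl (1S,8aR)-1-methyl-5-{(3S)-3-methyl-5-[(triisopropylsilyl)oxy]pentyl}-6-oxo-1,2,3,4,6,7,8,8a-octahydronaphthalene-1,7-dicarboxylate (C7 epimers/enol) | COC(=O)[C@@]1(C)CCCC2=C(CC[C@H](C)CCO[Si](C(C)C)(C(C)C)C(C)C)C(=O)C(C(=O)OCC=C)C[C@@H]12 | intermediate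
16 | (8S,8aR)-8-(methoxycarbonyl)-8-methyl-4-{(3S)-3-methyl-5-[(triisopropylsilyl)oxy]pentyl}-3-oxo-1,2,3,5,6,7,8,8a-octahydronaphthalene-2-carboxylic acid | COC(=O)[C@@]1(C)CCCC2=C(CC[C@H](C)CCO[Si](C(C)C)(C(C)C)C(C)C)C(=O)C(C(=O)O)C[C@@H]12 | intermediate (not isolated)
17 | methyl (1S,8aR)-1-methyl-5-{(3S)-3-methyl-5-[(triisopropylsilyl)oxy]pentyl}-6-oxo-1,2,3,4,6,7,8,8a-octahydronaphthalene-1-carboxylate | COC(=O)[C@@]1(C)CCCC2=C(CC[C@H](C)CCO[Si](C(C)C)(C(C)C)C(C)C)C(=O)CC[C@@H]12 | intermediate
18 | potassium salt of the extended dienol of 17 (C8–O−, C8=C9 and C1=C10; C4 and C5 as in 17) | COC(=O)[C@@]1(C)CCC=C2[C@H]1CCC([O-])=C2CC[C@H](C)CCO[Si](C(C)C)(C(C)C)C(C)C.[K+] | intermediate (not isolated)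
19 | methyl (1S,5R,8aR)-1,5-dimethyl-5-{(3S)-3-methyl-5-[(triisopropylsilyl)oxy]pentyl}-6-oxo-1,2,3,5,6,7,8,8a-octahydronaphthalene-1-carboxylate | COC(=O)[C@@]1(C)CCC=C2[C@H]1CCC(=O)[C@]2(C)CC[C@H](C)CCO[Si](C(C)C)(C(C)C)C(C)C | intermediate
20 | methyl (1S,5S,8aR)-1,5-dimethyl-5-{(3S)-3-methyl-5-[(triisopropylsilyl)oxy]pentyl}-6-methylidene-1,2,3,5,6,7,8,8a-octahydronaphthalene-1-carboxylate | COC(=O)[C@@]1(C)CCC=C2[C@H]1CCC(=C)[C@]2(C)CC[C@H](C)CCO[Si](C(C)C)(C(C)C)C(C)C | intermediate
21 | methyl (1S,5S,6R,8aR)-1,5,6-trimethyl-5-{(3S)-3-methyl-5-[(triisopropylsilyl)oxy]pentyl}-1,2,3,5,6,7,8,8a-octahydronaphthalene-1-carboxylate | COC(=O)[C@@]1(C)CCC=C2[C@H]1CC[C@@H](C)[C@]2(C)CC[C@H](C)CCO[Si](C(C)C)(C(C)C)C(C)C | intermediate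
22 | methyl (1S,5S,6R,8aR)-5-[(3S)-5-hydroxy-3-methylpentyl]-1,5,6-trimethyl-1,2,3,5,6,7,8,8a-octahydronaphthalene-1-carboxylate | COC(=O)[C@@]1(C)CCC=C2[C@H]1CC[C@@H](C)[C@]2(C)CC[C@H](C)CCO | intermediate
23 | methyl (1S,5S,6R,8aR)-5-[(3S)-5-acetoxy-3-methylpentyl]-1,5,6-trimethyl-1,2,3,5,6,7,8,8a-octahydronaphthalene-1-carboxylate | COC(=O)[C@@]1(C)CCC=C2[C@H]1CC[C@@H](C)[C@]2(C)CC[C@H](C)CCOC(C)=O | target

**Step count and risks**

Total step count: 14. Longest linear sequence: 11 steps (steps 1–4, then 8–14).

The three steps most likely to fail: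

Step 8 (key annulation). Three processes may go wrong. The α-methylene ketone may oligomerise or dimerise before the Michael donor captures it. The selection between the C5 epimers in the ring closure may be weak, because CO2Me and CH3 on C4 differ only modestly in size. The axial ester may lactonise onto the C10 alkoxide and be lost as carboxylate on dehydration. The fallback separates the two bond formations and uses a Lewis acid for the first. It sets out from 4 and 12 and comes back at 17. Iodide 4 should alkylate lithiated acetone N,N-dimethylhydrazone (LiN(i-Pr)2, THF, −78 → 0 °C) to give the hydrazone of (S)-6-methyl-8-[(triisopropylsilyl)oxy]octan-2-one F1. Buffered hydrolysis (aq. oxalic acid) should give the methyl ketone (S)-6-methyl-8-[(triisopropylsilyl)oxy]octan-2-one F2. Kinetic enolisation on the methyl side (LiN(i-Pr)2, TMSCl, −78 °C) should give the trimethylsilyl enol ether F3. Enone 13 is liberated from 12 (NaHCO3, CH2Cl2/H2O) and used at once in a Mukaiyama–Michael addition with F3 (TiCl4, CH2Cl2, −78 °C), which should give the 1,5-diketone methyl (1S)-1-methyl-2-{(7S)-7-methyl-3-oxo-9-[(triisopropylsilyl)oxy]nonyl}-3-oxocyclohexane-1-carboxylate F4. Aldol condensation under amine–acid catalysis (pyrrolidine, AcOH, toluene, 80 °C) closes ring B slowly, so C5 can equilibrate fully before closure, and gives 17.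

Step 10 (deconjugative methylation). The risks are competing γ-deprotonation at C5 (leading to the C5=C10 isomer and loss of C5 integrity), O-methylation, methylation at C7, and insufficient axial preference at C9. The fallback alkylates an aza-enolate instead of the potassium dienolate. It sets out from 17 and comes back at 19. Condensation of 17 with cyclohexylamine (TiCl4, Et3N, toluene) should give the N-cyclohexyl imine of 17 F5. Deprotonation (LiN(i-Pr)2, THF, −78 → 0 °C) and reaction with MeI should give the C9-methylated β,γ-unsaturated N-cyclohexyl imine F6, since such 1-azadienyl anions react at carbon only and through a tighter, more axial-selective transition state. Mild hydrolysis (aq. AcOH/NaOAc) returns ketone 19.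

Step 12 (hydrogenation). The risks are slow reduction of the hindered exocyclic alkene, migration of that alkene into ring B, partial reduction of C1=C10, and insufficient facial selectivity at C8. The fallback replaces hydrogenation by hydroboration and deoxygenation. It sets out from 20 and comes back at 21. Hydroboration with 9-BBN (THF, rt), which should add to the exocyclic alkene only and from the face opposite the axial C9 methyl, followed by oxidation (NaBO3, H2O), should give the 17-hydroxy analogue of 21 (C8 hydroxymethyl cis to the C9 methyl) F7. Iodination (I2, PPh3, imidazole) should give the 17-iodo analogue of 21 F8, and radical reduction (Bu3SnH, AIBN, benzene, 80 °C) gives 21.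

**Further compounds**

F1 | step 8 | N,N-dimethylhydrazone of (S)-6-methyl-8-[(triisopropylsilyl)oxy]octan-2-one | CN(C)N=C(C)CCC[C@H](C)CCO[Si](C(C)C)(C(C)C)C(C)C
F2 | step 8 | (S)-6-methyl-8-[(triisopropylsilyl)oxy]octan-2-one | CC(=O)CCC[C@H](C)CCO[Si](C(C)C)(C(C)C)C(C)C
F3 | step 8 | (S)-triisopropyl({3-methyl-7-[(trimethylsilyl)oxy]oct-7-en-1-yl}oxy)silane | C=C(O[Si](C)(C)C)CCC[C@H](C)CCO[Si](C(C)C)(C(C)C)C(C)C
F4 | step 8 | methyl (1S)-1-methyl-2-{(7S)-7-methyl-3-oxo-9-[(triisopropylsilyl)oxy]nonyl}-3-oxocyclohexane-1-carboxylate (C2 epimers) | COC(=O)[C@@]1(C)CCCC(=O)C1CCC(=O)CCC[C@H](C)CCO[Si](C(C)C)(C(C)C)C(C)C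
F5 | step 10 | N-cyclohexyl imine of 17 | COC(=O)[C@@]1(C)CCCC2=C(CC[C@H](C)CCO[Si](C(C)C)(C(C)C)C(C)C)C(=NC3CCCCC3)CC[C@@H]12
F6 | step 10 | N-cyclohexyl imine of 19 | COC(=O)[C@@]1(C)CCC=C2[C@H]1CCC(=NC3CCCCC3)[C@]2(C)CC[C@H](C)CCO[Si](C(C)C)(C(C)C)C(C)C
F7 | step 12 | 17-hydroxy analogue of 21 (C8 hydroxymethyl cis to the C9 methyl) | COC(=O)[C@@]1(C)CCC=C2[C@H]1CC[C@@H](CO)[C@]2(C)CC[C@H](C)CCO[Si](C(C)C)(C(C)C)C(C)C
F8 | step 12 | 17-iodo analogue of 21 (C8 iodomethyl cis to the C9 methyl) | COC(=O)[C@@]1(C)CCC=C2[C@H]1CC[C@@H](CI)[C@]2(C)CC[C@H](C)CCO[Si](C(C)C)(C(C)C)C(C)C
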